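**Plan**
- Cuts: C1′=C2′ (cross-metathesis); in the dihydropyranone first O1–C2 (lactonization), then C4–C5 and C3–C2 together; in the chain C7′–C8′ (aldol), the C6′ carbinol (ketone reduction) and C5′–C6′ (dithiane alkylation).
- Enabling feature: the ring segment C2(=O)–C3H=C4H–C5H2–C6H–O1 is a cis-vinylene between an acyl carbon and a CH2 that is β to the ring oxygen. C3/C4 can therefore come from acetylene used as a vicinal dianion (the alkyne is a temporary oxidation level), C5–C6–O1 from a terminal epoxide, and C2 from CO2.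
- Forward: (S)-2-vinyloxirane, acetylide and CO2 give the hydroxy-ynoic acid in one flask; cis-semihydrogenation removes the alkyne helper and the ring closes. The chain grows from (S)-epichlorohydrin via allyl oxirane and a methyl ketone, by aldol to cinnamaldehyde and syn reduction. The halves are joined last by cross-metathesis, then the acetonide is removed.
- Stereochemistry: C6 from hydrolytic kinetic resolution (catalyst control); C4′ from (S)-epichlorohydrin; C8′ by 1,5-anti induction in the boron aldol; C6′ by chelation-controlled 1,3-syn reduction; C3=C4 Z from syn hydrogenation, C1′=C2′ E from metathesis, C9′=C10′ E from cinnamaldehyde.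

Key step: step 2

Remark: ring atoms are numbered O1, C2 (C=O), C3, C4, C5, C6; chain carbons run from C1′ (on C6) to C10′ (bearing phenyl). (S)-2-Vinyloxirane can also be bought; step 1 is kept to show where C6 comes from.

**Route**

Step 1
Reactants: 1 rac-2-vinyloxirane
Product: 2 (S)-2-vinyloxirane
Conditions: (S,S)-(salen)Co(OAc) [trivalent cobalt; salen = N,N′-bis(3,5-di-tert-butylsalicylidene)-1,2-cyclohexanediamine dianion] (0.5 mol%), H2O (0.55 equiv), neat, 0 → 20 °C; distillation
Reagents that add atoms: none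
Why: Hydrolytic kinetic resolution, in which the chiral cobalt–salen catalyst hydrolyses the R epoxide at its terminal carbon, so the unreacted S enantiomer carrying the future C6 should be recovered by distillation from the diol.

Step 2
Reactants: 2 (S)-2-vinyloxirane
Product: 5 (R)-5-hydroxyhept-6-en-2-ynoic acid, via lithium (R)-hex-1-en-5-yn-3-olate 3 (not isolated), via dilithium (R)-3-oxidohex-1-en-5-yn-6-ide 4 (not isolated)
Conditions: LiC≡CH·H2NCH2CH2NH2 (1.5 equiv), DMSO, 10 → 20 °C; then THF, n-BuLi (2.5 equiv), 0 °C; CO2 (1 atm), 0 → 20 °C; aq. HCl to pH 2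
Reagents that add atoms: lithium acetylide–ethylenediamine complex, [Li+].[C-]#C.NCCN; carbon dioxide, O=C=O
Why: The acetylide opens the oxirane of 2 by SN2 attack at the unsubstituted ring carbon (future C5), which makes the C4–C5 bond and frees O1 as alkoxide 3; a second deprotonation at the new terminal alkyne gives dianion 4, whose sp carbanion adds to CO2 and makes the C3–C2 bond, so acetylene serves as a vicinal dianion linchpin between epoxide and CO2. The closest known reaction type is the ethynylation of a terminal epoxide followed by carboxylation of the homopropargylic alkoxide dianion, the classical entry to 5-hydroxyalk-2-ynoic acids and 6-substituted 5,6-dihydropyran-2-ones, here run in one flask. No ring closes in this step, because the linear alkyne cannot lactonize; the six-membered ring closes in step 3 by 6-exo-trig attack of O1 on the carboxyl carbon once the triple bond is a Z alkene. No stereocenter is formed, and C6 keeps the configuration of 2 because substitution occurs at the neighbouring CH2. The step needs attack at the terminal epoxide carbon rather than at the allylic carbon or in the SN2′ sense at the vinyl terminus, which a hard acetylide in DMSO without Lewis acid should secure, and C- rather than O-carboxylation, which holds because the carbonate formed at O1 is reversible and is lost as CO2 on acidification.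

Step 3
Reactants: 5 (R)-5-hydroxyhept-6-en-2-ynoic acid
Product: 7 (R)-6-vinyl-5,6-dihydro-2H-pyran-2-one, via (R,Z)-5-hydroxyhepta-2,6-dienoic acid 6 (not isolated)
Conditions: H2 (1 atm), Pd/CaCO3 poisoned with Pb(OAc)2 (Lindlar catalyst), quinoline, EtOAc, 20 °C; then p-TsOH (cat.), CH2Cl2, 20 °C
Reagents that add atoms: none
Why: Lindlar semihydrogenation adds H2 syn to the conjugated alkyne faster than to the vinyl group and so removes the alkyne helper, and the Z 5-hydroxy-2-enoic acid should then close to the δ-lactone under acid catalysis (6-exo-trig lactonization) without touching C6.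

Step 4
Reactants: 8 (S)-epichlorohydrin
Product: 10 (S)-2-allyloxirane, via (S)-1-chloropent-4-en-2-ol 9 (not isolated)
Conditions: CH2=CHMgBr, CuI (10 mol%), THF, −40 °C; aq. NH4Cl; then NaOH (powder), Et2O, 20 °C
Reagents that add atoms: vinylmagnesium bromide, C=C[Mg]Br
Why: Copper-catalysed Grignard opening of the epoxide at its terminal carbon followed by Williamson closure of the chlorohydrin transposes the epoxide without involving the stereocenter, so C4′ comes from the chiral pool.

Step 5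
Reactants: 10 (S)-2-allyloxirane
Product: 11 (S)-1-(2-methyl-1,3-dithian-2-yl)pent-4-en-2-ol
Conditions: 2-methyl-1,3-dithiane, n-BuLi, THF, −30 °C; then 10, −30 → 0 °C
Reagents that add atoms: 2-methyl-1,3-dithiane, CC1SCCCS1
Why: Dithiane umpolung, in which the lithiated dithiane (an acetyl anion equivalent) opens the terminal epoxide by SN2 attack at the CH2 carbon and leaves the carbinol stereocenter untouched.

Step 6
Reactants: 11 (S)-1-(2-methyl-1,3-dithian-2-yl)pent-4-en-2-ol
Product: 12 2-[(S)-2-[(4-methoxybenzyl)oxy]pent-4-en-1-yl]-2-methyl-1,3-dithiane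
Conditions: NaH, 4-methoxybenzyl chloride, n-Bu4NI (cat.), THF/DMF, 0 → 20 °C
Reagents that add atoms: 4-methoxybenzyl chloride, COc1ccc(CCl)cc1
Why: Williamson etherification installs the 4-methoxybenzyl ether that is needed as the β-alkoxy director of the later 1,5-anti aldol.

Step 7
Reactants: 12 2-[(S)-2-[(4-methoxybenzyl)oxy]pent-4-en-1-yl]-2-methyl-1,3-dithiane
Product: 13 (S)-4-[(4-methoxybenzyl)oxy]hept-6-en-2-one
Conditions: MeI, CaCO3, MeCN/H2O (9:1), 45 °C
Reagents that add atoms: water, O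
Why: Alkylative dithiane hydrolysis (S-methylation, then hydrolysis of the sulfonium) should unmask the methyl ketone under near-neutral conditions that spare the benzylic ether, the alkene and the β-alkoxy ketone.

Step 8
Reactants: 13 (S)-4-[(4-methoxybenzyl)oxy]hept-6-en-2-one; 14 (E)-cinnamaldehyde
Product: 16 (1E,3R,7S)-3-hydroxy-7-[(4-methoxybenzyl)oxy]-1-phenyldeca-1,9-dien-5-one, via dibutylboron enolate 15 (not isolated)
Conditions: n-Bu2BOTf, i-Pr2NEt, Et2O, −78 °C; then 14, −78 °C; MeOH, pH 7 buffer, H2O2, 0 °C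
Reagents that add atoms: none
Why: Boron-mediated aldol of a β-alkoxy methyl ketone, with kinetic enolization on the methyl side and 1,5-anti induction from the β-alkoxy stereocenter through a boat-like transition state, should set the new carbinol C8′ as R, anti to C4′.

Step 9
Reactants: 16 (1E,3R,7S)-3-hydroxy-7-[(4-methoxybenzyl)oxy]-1-phenyldeca-1,9-dien-5-one
Product: 18 (1E,3R,5S,7S)-7-[(4-methoxybenzyl)oxy]-1-phenyldeca-1,9-diene-3,5-diol, via diethylboron chelate 17 (not isolated)
Conditions: Et2BOMe, THF/MeOH (4:1), −78 °C; NaBH4, −78 °C; AcOH, then MeOH co-evaporation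
Reagents that add atoms: none
Why: Narasaka–Prasad reduction, in which external hydride attacks the six-membered boron chelate of the β-hydroxy ketone axially, should give the 1,3-syn diol at C6′, which together with the 1,5-anti aldol makes C4′/C6′ anti.

Step 10
Reactants: 18 (1E,3R,5S,7S)-7-[(4-methoxybenzyl)oxy]-1-phenyldeca-1,9-diene-3,5-diol
Product: 19 (4R,6R)-4-[(2S)-2-[(4-methoxybenzyl)oxy]pent-4-en-1-yl]-2,2-dimethyl-6-[(E)-2-phenylethenyl]-1,3-dioxane
Conditions: 2,2-dimethoxypropane, PPTS (cat.), CH2Cl2, 20 °C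
Reagents that add atoms: 2,2-dimethoxypropane, COC(C)(C)OC
Why: Acid-catalysed transketalization gives the syn-1,3-diol acetonide, which shields the cinnamyl-type alcohol from DDQ and from the ruthenium carbene.

Step 11
Reactants: 19 (4R,6R)-4-[(2S)-2-[(4-methoxybenzyl)oxy]pent-4-en-1-yl]-2,2-dimethyl-6-[(E)-2-phenylethenyl]-1,3-dioxane
Product: 20 (2S)-1-[(4R,6R)-2,2-dimethyl-6-[(E)-2-phenylethenyl]-1,3-dioxan-4-yl]pent-4-en-2-ol
Conditions: DDQ, CH2Cl2/pH 7 buffer (10:1), 0 °C
Reagents that add atoms: none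
Why: Oxidative cleavage of the 4-methoxybenzyl ether by DDQ (hydride abstraction from the electron-rich benzylic position, then hydrolysis) should free the C4′ hydroxyl while the acetonide, alkenes and stereocenters stay untouched.

Step 12
Reactants: 20 (2S)-1-[(4R,6R)-2,2-dimethyl-6-[(E)-2-phenylethenyl]-1,3-dioxan-4-yl]pent-4-en-2-ol; 7 (R)-6-vinyl-5,6-dihydro-2H-pyran-2-one
Product: 21 (6R)-6-[(1E,4S)-5-[(4R,6R)-2,2-dimethyl-6-[(E)-2-phenylethenyl]-1,3-dioxan-4-yl]-4-hydroxypent-1-en-1-yl]-5,6-dihydro-2H-pyran-2-one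
Conditions: 7 (3 equiv), second-generation Hoveyda–Grubbs catalyst RuCl2(H2IMes)(=CH-C6H4-2-OiPr) (5 mol%), CH2Cl2, 40 °C
Reagents that add atoms: none
Why: Olefin cross-metathesis between the terminal homoallylic alkene and the allylic vinyl group of the lactone should give the E alkene under thermodynamic control, the conjugated ring alkene and the hindered disubstituted styryl alkene being poor substrates.

Step 13
Reactants: 21 (6R)-6-[(1E,4S)-5-[(4R,6R)-2,2-dimethyl-6-[(E)-2-phenylethenyl]-1,3-dioxan-4-yl]-4-hydroxypent-1-en-1-yl]-5,6-dihydro-2H-pyran-2-one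
Product: 22 (6R)-6-[(1E,4S,6R,8R,9E)-4,6,8-trihydroxy-10-phenyldeca-1,9-dien-1-yl]-5,6-dihydro-2H-pyran-2-one
Conditions: AcOH/H2O (4:1), 40 °C
Reagents that add atoms: none
Why: Mild acid-catalysed acetal hydrolysis should release the syn diol without opening the lactone, ionizing the allylic carbinols or touching any stereocenter.

**Compound list**

1 | rac-2-vinyloxirane (3,4-epoxybut-1-ene) | C=CC1CO1 | starting material
2 | (S)-2-vinyloxirane | C=C[C@H]1CO1 | intermediate
3 | lithium (R)-hex-1-en-5-yn-3-olate | C#CC[C@@H]([O-])C=C.[Li+] | intermediate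
4 | dilithium (R)-3-oxidohex-1-en-5-yn-6-ide | [Li+].[Li+].[C-]#CC[C@@H]([O-])C=C | intermediate
5 | (R)-5-hydroxyhept-6-en-2-ynoic acid | OC(=O)C#CC[C@@H](O)C=C | intermediate
6 | (R,Z)-5-hydroxyhepta-2,6-dienoic acid | OC(=O)/C=C\C[C@@H](O)C=C | intermediate
7 | (R)-6-vinyl-5,6-dihydro-2H-pyran-2-one | O=C1C=CC[C@H](C=C)O1 | intermediate
8 | (S)-epichlorohydrin | ClC[C@@H]1CO1 | starting material
9 | (S)-1-chloropent-4-en-2-ol | ClC[C@@H](O)CC=C | intermediate
10 | (S)-2-allyloxirane | C=CC[C@H]1CO1 | intermediate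
11 | (S)-1-(2-methyl-1,3-dithian-2-yl)pent-4-en-2-ol | CC1(C[C@@H](O)CC=C)SCCCS1 | intermediate
12 | 2-[(S)-2-[(4-methoxybenzyl)oxy]pent-4-en-1-yl]-2-methyl-1,3-dithiane | CC1(C[C@@H](OCc2ccc(OC)cc2)CC=C)SCCCS1 | intermediate
13 | (S)-4-[(4-methoxybenzyl)oxy]hept-6-en-2-one | CC(=O)C[C@@H](OCc1ccc(OC)cc1)CC=C | intermediate
14 | (E)-cinnamaldehyde | O=C/C=C/c1ccccc1 | starting material
15 | dibutyl{[(S)-4-[(4-methoxybenzyl)oxy]hepta-1,6-dien-2-yl]oxy}borane (dibutylboron enolate) | C=C(OB(CCCC)CCCC)C[C@@H](OCc1ccc(OC)cc1)CC=C | intermediate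
16 | (1E,3R,7S)-3-hydroxy-7-[(4-methoxybenzyl)oxy]-1-phenyldeca-1,9-dien-5-one | C=CC[C@H](OCc1ccc(OC)cc1)CC(=O)C[C@@H](O)/C=C/c1ccccc1 | intermediate
17 | O-diethylboryl derivative of 16 (diethylboron chelate) | C=CC[C@H](OCc1ccc(OC)cc1)CC(=O)C[C@@H](OB(CC)CC)/C=C/c1ccccc1 | intermediate
18 | (1E,3R,5S,7S)-7-[(4-methoxybenzyl)oxy]-1-phenyldeca-1,9-diene-3,5-diol | C=CC[C@H](OCc1ccc(OC)cc1)C[C@@H](O)C[C@@H](O)/C=C/c1ccccc1 | intermediate
19 | (4R,6R)-4-[(2S)-2-[(4-methoxybenzyl)oxy]pent-4-en-1-yl]-2,2-dimethyl-6-[(E)-2-phenylethenyl]-1,3-dioxane | C=CC[C@H](OCc1ccc(OC)cc1)C[C@@H]1C[C@H](/C=C/c2ccccc2)OC(C)(C)O1 | intermediate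
20 | (2S)-1-[(4R,6R)-2,2-dimethyl-6-[(E)-2-phenylethenyl]-1,3-dioxan-4-yl]pent-4-en-2-ol | C=CC[C@H](O)C[C@@H]1C[C@H](/C=C/c2ccccc2)OC(C)(C)O1 | intermediate
21 | (6R)-6-[(1E,4S)-5-[(4R,6R)-2,2-dimethyl-6-[(E)-2-phenylethenyl]-1,3-dioxan-4-yl]-4-hydroxypent-1-en-1-yl]-5,6-dihydro-2H-pyran-2-one | O=C1C=CC[C@H](/C=C/C[C@H](O)C[C@@H]2C[C@H](/C=C/c3ccccc3)OC(C)(C)O2)O1 | intermediate
22 | (6R)-6-[(1E,4S,6R,8R,9E)-4,6,8-trihydroxy-10-phenyldeca-1,9-dien-1-yl]-5,6-dihydro-2H-pyran-2-one | O=C1C=CC[C@H](/C=C/C[C@H](O)C[C@@H](O)C[C@@H](O)/C=C/c2ccccc2)O1 | target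

**Count and risks**

Total steps: 13. Longest linear sequence: 10 steps (steps 4 to 13); the lactone branch (steps 1 to 3) joins at step 12.

Steps most likely to fail:

1. Step 2. The acetylide may attack the allylic epoxide carbon or add in the SN2′ sense, and carboxylation of the alkynyl anion may be incomplete in the amine-containing medium. The fallback sets out from 2 and returns at 7, building C4–C5 by dithiane alkylation and C3=C4 by Z-olefination. Compound 2 would be opened at its terminal carbon with unhindered 2-lithio-1,3-dithiane (THF, −30 °C) to give (R)-1-(1,3-dithian-2-yl)but-3-en-2-ol F1. Silylation (TBSCl, imidazole, DMF) would give tert-butyl{[(R)-1-(1,3-dithian-2-yl)but-3-en-2-yl]oxy}dimethylsilane F2. Unmasking (MeI, CaCO3, MeCN/H2O) would give (R)-3-[(tert-butyldimethylsilyl)oxy]pent-4-enal F3. Still–Gennari olefination (methyl bis(2,2,2-trifluoroethyl)phosphonoacetate, KN(SiMe3)2, 18-crown-6, THF, −78 °C) would give methyl (R,Z)-5-[(tert-butyldimethylsilyl)oxy]hepta-2,6-dienoate F4. Aqueous HF in MeCN would then remove the silyl group, and the Z hydroxy ester should lactonize to 7.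

2. Step 12. The catalyst may engage the styryl double bond (loss of styrene or ring closure), the terminal alkene may homodimerize, or the free alcohol may isomerize through ruthenium hydrides. The fallback sets out from 13 and 7 and returns at 21, doing the metathesis before any styryl group exists. Cross-metathesis of 13 with 7 under the step 12 conditions would give (6R)-6-[(1E,4S)-4-[(4-methoxybenzyl)oxy]-6-oxohept-1-en-1-yl]-5,6-dihydro-2H-pyran-2-one F5. Boron aldol with 14 as in step 8 would give (6R)-6-[(1E,4S,8R,9E)-8-hydroxy-4-[(4-methoxybenzyl)oxy]-6-oxo-10-phenyldeca-1,9-dien-1-yl]-5,6-dihydro-2H-pyran-2-one F6. Chelation-controlled reduction as in step 9 would give (6R)-6-[(1E,4S,6S,8R,9E)-6,8-dihydroxy-4-[(4-methoxybenzyl)oxy]-10-phenyldeca-1,9-dien-1-yl]-5,6-dihydro-2H-pyran-2-one F7. Acetonide formation as in step 10 would give (6R)-6-[(1E,4S)-5-[(4R,6R)-2,2-dimethyl-6-[(E)-2-phenylethenyl]-1,3-dioxan-4-yl]-4-[(4-methoxybenzyl)oxy]pent-1-en-1-yl]-5,6-dihydro-2H-pyran-2-one F8. DDQ as in step 11 would then give 21.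

3. Step 8. The 1,5-anti induction may erode with the conjugated aldehyde, or the aldol may dehydrate to the dienone. The fallback sets out from 13 and returns at 16, replacing substrate control by catalyst control. Kinetic silylation (LiN(i-Pr)2, Me3SiCl, THF, −78 °C) would give trimethyl{[(S)-4-[(4-methoxybenzyl)oxy]hepta-1,6-dien-2-yl]oxy}silane F9. A Lewis-base-catalysed Mukaiyama aldol with 14 (SiCl4, chiral bisphosphoramide of the enantiomer that delivers the 3R carbinol, i-Pr2NEt, CH2Cl2, −78 °C) would then give 16.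

**Further compounds**

F1 | step 2 | (R)-1-(1,3-dithian-2-yl)but-3-en-2-ol | C=C[C@H](O)CC1SCCCS1
F2 | step 2 | tert-butyl{[(R)-1-(1,3-dithian-2-yl)but-3-en-2-yl]oxy}dimethylsilane | C=C[C@H](O[Si](C)(C)C(C)(C)C)CC1SCCCS1
F3 | step 2 | (R)-3-[(tert-butyldimethylsilyl)oxy]pent-4-enal | C=C[C@H](O[Si](C)(C)C(C)(C)C)CC=O
F4 | step 2 | methyl (R,Z)-5-[(tert-butyldimethylsilyl)oxy]hepta-2,6-dienoate | C=C[C@H](O[Si](C)(C)C(C)(C)C)C/C=C\C(=O)OC
F5 | step 12 | (6R)-6-[(1E,4S)-4-[(4-methoxybenzyl)oxy]-6-oxohept-1-en-1-yl]-5,6-dihydro-2H-pyran-2-one | O=C1C=CC[C@H](/C=C/C[C@H](OCc2ccc(OC)cc2)CC(C)=O)O1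
F6 | step 12 | (6R)-6-[(1E,4S,8R,9E)-8-hydroxy-4-[(4-methoxybenzyl)oxy]-6-oxo-10-phenyldeca-1,9-dien-1-yl]-5,6-dihydro-2H-pyran-2-one | O=C1C=CC[C@H](/C=C/C[C@H](OCc2ccc(OC)cc2)CC(=O)C[C@@H](O)/C=C/c2ccccc2)O1
F7 | step 12 | (6R)-6-[(1E,4S,6S,8R,9E)-6,8-dihydroxy-4-[(4-methoxybenzyl)oxy]-10-phenyldeca-1,9-dien-1-yl]-5,6-dihydro-2H-pyran-2-one | O=C1C=CC[C@H](/C=C/C[C@H](OCc2ccc(OC)cc2)C[C@@H](O)C[C@@H](O)/C=C/c2ccccc2)O1
F8 | step 12 | (6R)-6-[(1E,4S)-5-[(4R,6R)-2,2-dimethyl-6-[(E)-2-phenylethenyl]-1,3-dioxan-4-yl]-4-[(4-methoxybenzyl)oxy]pent-1-en-1-yl]-5,6-dihydro-2H-pyran-2-one | O=C1C=CC[C@H](/C=C/C[C@H](OCc2ccc(OC)cc2)C[C@@H]2C[C@H](/C=C/c3ccccc3)OC(C)(C)O2)O1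
F9 | step 8 | trimethyl{[(S)-4-[(4-methoxybenzyl)oxy]hepta-1,6-dien-2-yl]oxy}silane | C=C(O[Si](C)(C)C)C[C@@H](OCc1ccc(OC)cc1)CC=C
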